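Two earlier flasks of solid E turning into L, oak and maple, are compared here per litre of solution, and as read from the straight stretches of their readings maple's L climbs faster than oak's, 0.0712 M d⁻¹ against 0.0201 M d⁻¹; this daily gain of L per litre after the early lag I call the litre climb, the apparent zero-order rate.

| setting | oak | maple | eta | zeta |
|---|---|---|---|---|
| E | 0.67 M | 1.2 M | 1.1 M | 0.60 M |
| temperature | 5 °C | 16 °C | 20 °C | 0 °C |
| remark | run made earlier | run made earlier |  |  |
| time |  |  | 6.0 d | 6.0 d |

| run | time / d | L / % |
|---|---|---|
| oak | 0.500 | 0.2 |
| oak | 1.67 | 0.3 |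
| oak | 4.00 | 3.3 |
| oak | 5.00 | 5.2 |
| oak | 6.00 | 9.7 |
| oak | 8.00 | 15.3 |
| maple | 0.250 | 2.0 |
| maple | 0.833 | 0 |
| maple | 1.67 | 2.1 |
| maple | 2.50 | 6.5 |
| maple | 3.00 | 9.5 |
| maple | 4.00 | 15.4 |

(each reading ± 1 percentage point)

- as a solid, counted per litre of solution: E
- the numbers in the tables scatter by 1 percentage point (one standard deviation)
- at the start none of E is in solution
- what has only dissolved of E counts as not reacted

- which of the two ends with the higher amount of L, in percent of the E charged ("neither" if they lie within 2 percentage points) (eta / zeta / neither)
- L at the end, in percent of the E charged, eta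
- L at the end, in percent of the E charged, zeta

Why per litre and not in per cent? A per cent belongs to a charge and the charges differ, whereas solid E that must dissolve first may hold the solution steady while solid stands, so the litre climb is what I expect to carry between flasks.

Do these runs prove that? No, and that is the weak spot: oak and maple differ in charge as well as temperature, so booking the factor 3.54 between their climbs to the step from 5 °C to 16 °C is my assumption.

What follows for the new flasks? Spreading that factor evenly on a logarithmic scale gives a climb of 0.113 M d⁻¹ for eta and 0.0113 M d⁻¹ for zeta, and the lags read from the lines, 2.90 d for oak and 1.40 d for maple, treated alike become 1.08 d and 4.03 d, so climb times days left over charge gives me 50.5 % for eta, higher than the 3.71 % for zeta.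

Can eta's charge carry that line? It asks for 0.555 M of L, less than the 1.1 M charged.

Which figure do you trust less? Zeta's, which rests on 1.97 d of rising after an extrapolated lag, with readings scattering by 1 percentage point.

The forecast names eta as the higher, with 45 % for eta and 4.5 % for zeta, holding that the rate “should not depend on the E charged”; its eta lies below mine and its zeta above mine.

The simulation gives 46.0 % for eta and 2.52 % for zeta, so eta ends higher.

    D ⇌ Z (K = 0.580, k = 0.0740 h⁻¹, Ea = 93.0 kJ mol⁻¹, ΔH = −38.0 kJ mol⁻¹)
    Q → L (k = 0.0450 h⁻¹, Ea = 102 kJ mol⁻¹)
    J → Q (k = 0.0430 h⁻¹, Ea = 89.0 kJ mol⁻¹)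
    E ⇌ J, rate k4*(cs4 - [J]) while solid is left; crystals form when [J] > cs4 (solubility = 0.520 M, k = 0.0210 h⁻¹)
    Q → D (k = 0.0300 h⁻¹, Ea = 110 kJ mol⁻¹)
    (constants at 20 °C)

Eta's result, spread over its days after the lag, is worth 0.103 M d⁻¹ against the 0.113 M d⁻¹ reckoned. The neighbouring flask is eta again with 0.44 M of E, read at 6.00 d, and the same climb and lag ask there for 0.555 M of L, more than that charge. That flask shows L at 59.0 % of its charge, D at 25.0 %, Z at 14.4 %, and 0.74 % of the E charged still there, solid or dissolved.

(The runs are calculated with constants of no real substance, noise included.)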